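## Structural features

The target joins a 2-methoxy-3,5-dimethyl-4-pyrone (atoms primed, ring oxygen O1') through C6' to the fully substituted C7 of a cis-fused bicyclo[4.2.0]octene. The carbocycle is numbered C1 (methylated fusion carbon), C2 (OCH), C3=C4 (C3 methylated), C5 (methylated, oxygenated), C6 (fusion CH), C7, C8 (CHMe), and a peroxide bridges C2 and C5. All six sp3 ring carbons (C1, C2, C5, C6, C7, C8) are contiguous stereocentres and three of them (C1, C5, C7) are fully substituted. On the cyclobutane the methyls at C1, C7 and C8 all lie on the exo face (turned away from the six-membered ring) and the pyrone is endo; the peroxide sits on the face of the six-membered ring anti to the cyclobutane (called the anti face below). The O–O bond is the fragile group (reductants, phosphines, low-valent metals, heat, and base through the C2 hydrogen in a Kornblum–DeLaMare rearrangement). The cyclohexadiene from which it must come is acid-labile and can open electrocyclically, and any cation at C5 is a cyclobutylcarbinyl cation. The real difficulty is the tetrasubstituted cyclobutane with two quaternary carbons and four contiguous stereocentres as one enantiomer. Two features are exploited: the C6–C7 bond is anti to the C5–O bond, the signature of a backside opening of a C5–C6 oxirane by a carbanion at C7; and the ring C1–C6 without C7 and C8 has a mirror plane through C1 and C4, so it can come from an achiral Birch product in which one stereocentre at C8 chooses between two mirror-related oxiranes.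

## Logic of the disconnections

30 to 29. The two C–O bonds at C2 and C5 are cut (retro [4+2] with dioxygen). The peroxide tolerates almost nothing, so it is made last. This removes two stereocentres and the only fragile group. The forward step must add oxygen as a cycloaddition, and only to the anti face.

29 to 27. The C4=C5 double bond is exchanged for a C5–OH and a C4–H. The diene is acid- and heat-sensitive, so it is unmasked one step before use, and the C5 oxygen is the one released by the key step. The precursor is a robust tertiary alcohol. The forward elimination must go toward C4 (not C6 or the methyl) and must avoid a cation at C5.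

27 to 26 to 25. The O–CH3 bond and then the O1'–C2' bond are cut. This is the standard triketide logic and leaves an open-chain 3,5-diketo ester. The forward steps must methylate the lactone carbonyl oxygen rather than the 4-hydroxyl, and must close the ring next to a quaternary carbon.

25 to 24 to 21 and 22. After adjusting the oxidation level, the C6'–C5' bond is cut. All seven remaining pyrone carbons then come from one commercial piece, 22. The forward addition has to take place at an aldehyde on a fully substituted cyclobutane carbon.

21 to 19 to 18. The aldehyde goes back to the nitrile, and the C2=C3 alkene goes back to the C2–C3 oxirane. The nitrile is the activating group of the key step and the oxirane is the relic of the symmetric precursor. The forward steps are a half-reduction of a hindered nitrile and an oxygen removal that spares the tertiary alcohol.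

18 to 15 (key). The C6–C7 bond is cut. This removes the cyclobutane, one C–C bond and three stereocentres (C1, C6, C7), and leaves a bis-epoxide whose ring is mirror-symmetric with a single reagent-derived stereocentre at C8. The forward step must close four-membered rather than five-membered, choose C6 over C2, and put the nitrile endo.

15 to 13. The four C–O bonds of the two oxiranes are cut, giving a skipped diene. Both oxygens must enter cis to the C1 methyl, away from the side chain.

13 to 11 to 9. The C7–CH3 bond is cut and the nitrile is traced to an ester. C7 needs no control because it is planarised in the key step.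

9 to 7 and 8. The C8–CH3 bond is cut. This is the only point of absolute stereocontrol, and the precursor is an achiral enoate. The forward step must select a face catalytically at a beta-carbon that carries a tertiary alkyl group.

7 to 4 and 5, then to 3 and 1. The C7=C8 alkene is cut by olefination, the carbinol is traced to the ester, and the C1–CH3 bond and the two ring hydrogens are removed to reach the arene. The forward Birch alkylation must alkylate at the ipso carbon.

## Other disconnections considered

Alternative 1: The cut takes C3 with its methyl out of the six-membered ring (C2–C3 and C3–C4 broken, C2–C4 made) and leads to the silyl enol ether A1 of a bicyclo[3.2.0]heptan-2-one. In the forward step chloro(methyl)carbene A2 would add to the enol ether double bond of A1, and the siloxychlorocyclopropane would open with loss of chloride to the 2-methylcyclohexenone A3.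
- In its favour: the ketone behind A1 can enolise only away from the quaternary C1, so the site of insertion is not in doubt, and the C2 oxygen and C3 methyl arrive together.
- Better than the chosen plan on one point: A3 could reach the 2,4-diene through its dienyl triflate with no regiochemical question, whereas step 15 depends on the direction of an elimination.
- Against it: the cut does not touch the cyclobutane, so C1, C6, C7, C8 and both quaternary carbons would still have to be set in a separate synthesis of A1. The carbene is generated under strongly basic conditions and must add next to a quaternary carbon. C5 of A3 is a stereocentre made only to be destroyed. The C7 arm of A3 needs deprotection and oxidation before the pyrone can be built.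
- Comparison: structurally the chosen plan solves the cyclobutane and uses the hidden symmetry, while this one only adjusts ring size. Mechanistically both key steps are stereospecific, and the alternative has no group-selectivity question. In step count no saving is expected, because A1 cannot be simpler to reach than 15.

Alternative 2: The cut is a retro [2+2] through C6–C7 and C1–C8 and leads to the achiral quinol tiglate A4. In the forward step A4, bound to a chiral Lewis acid, would be irradiated; the tiglate alkene would add across one of the two enantiotopic enone alkenes and give the tricyclic lactone A5.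
- In its favour: A4 should be available in two operations from a commercial phenol. One step would form two C–C bonds, the cyclobutane, the cis fusion and all four cyclobutane stereocentres. The E geometry of the tiglate encodes the cis C7/C8 methyls and the tether forces the carboxyl carbon endo, where the pyrone must be.
- Better or equal: on step economy it is clearly better (the chosen plan needs eight steps to the comparable stage 18). In resting on one catalytic stereo-determining event it is the equal of the chosen plan.
- Against it: cross-conjugated cyclohexadienones have fast competing excited-state channels (lumiketone rearrangement), and a Lewis acid can trigger a dienone–phenol-type acyloxy shift. An ester tether prefers the extended conformation that keeps the alkene away from the ring. Both new bonds end at or next to fully substituted carbons. A triplet 1,4-diradical could scramble C8. Enantioselective Lewis-acid-mediated [2+2] photocycloaddition is established for simpler enones only. Afterwards the C5 oxygen of A5 (syn to C7) and the C2 ketone must be reworked into the diene, and the hindered carboxyl carbon turned into the pyrone.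
- Comparison: both plans use a mirror plane of the six-membered ring (here the one through C2 and C5). An excited-state reaction with several competing channels stands against a ground-state SN2 closure with close analogy. It is the shorter but riskier plan.

Alternative 3: The cut is inside the pyrone (O1'–C2' and C3'–C4') and leads to the dioxinone A6 and 1-methoxypropyne A8. In the forward step heating A6 would release the acylketene A7, which would combine with A8 in a [4+2] sense to give the complete methoxypyrone A9.
- In its favour, and better than steps 13 and 14: the heterocycle arrives complete and correctly O-methylated in one neutral thermal step. Regiochemistry is fixed by polarity (the nucleophilic carbon of A8 to the ketene carbon). There is no question of 2-methoxy-4-pyrone against 4-methoxy-2-pyrone, and no strong alkylating agent near the tertiary oxygen.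
- Against it: it disconnects the heterocycle only. A9 is the triethylsilyl ether of 27, so the carbocycle must still be made as in the chosen plan. A6 has to be assembled on the hindered C7 acyl group, which is no easier than step 11. The C5 hydroxyl must be protected and released, because an acylketene acylates alcohols. A8 is volatile and sensitive, and A7 may dimerise.
- Comparison: the two plans are complementary (this one could replace steps 12–14). Both key steps are precedented in type. Preparing A6 plus protection and deprotection is at best equal in step count to steps 11–14.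

Key step: step 8

Remark (assumption): in step 4 the antipode of Tol-BINAP is taken that delivers methyl to the face of 7 leading to the (3S) ester 9; both antipodes are commercial, and the sense should be confirmed on a model enoate.

Remark (structure check and design changes): the configurations of 15 and 18 were compared centre by centre with 30 and agree (C1, C6, C7, C8 as in the target; both oxygens of 18 on the anti face), so no structure needed correction. Three design changes are made: C7 of 15 is used as an epimer mixture; the nitrile is half-reduced to the aldehyde instead of hydrolysed; the C5 hydroxyl is kept until the penultimate step.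

## Steps

Step 1
Reactants: 1 methyl 3,5-dimethylbenzoate
Product: 3 methyl 1,3,5-trimethylcyclohexa-2,5-diene-1-carboxylate (achiral), via lithium dienolate 2 (not isolated)
Conditions: Li, NH3(l)/THF, t-BuOH (1 equiv), −78 °C; then MeI, −78 °C → rt
Reagents that add atoms: iodomethane, CI
Why: Birch reductive alkylation: the benzoate takes up two electrons at the ipso and para carbons, and the resulting ester dienolate 2 is methylated at the ipso carbon, which gives the quaternary C1 and the skipped diene; 3 keeps the mirror plane through C1 and C4.

Step 2
Reactants: 3 methyl 1,3,5-trimethylcyclohexa-2,5-diene-1-carboxylate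
Product: 4 (1,3,5-trimethylcyclohexa-2,5-dien-1-yl)methanol
Conditions: LiAlH4, Et2O, 0 °C
Reagents that add atoms: none
Why: Hydride reduction of an ester to the primary alcohol; the unconjugated trisubstituted alkenes are inert and no stereocentre is involved.

Step 3
Reactants: 4 (1,3,5-trimethylcyclohexa-2,5-dien-1-yl)methanol; 5 methyl (triphenylphosphoranylidene)acetate
Product: 7 methyl (2E)-3-(1,3,5-trimethylcyclohexa-2,5-dien-1-yl)prop-2-enoate, via 1,3,5-trimethylcyclohexa-2,5-diene-1-carbaldehyde 6 (not isolated)
Conditions: (COCl)2, DMSO, CH2Cl2, −78 °C; Et3N, −78 → 0 °C; then 5, 0 °C → rt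
Reagents that add atoms: none
Why: Swern oxidation followed in the same flask by a Wittig reaction of the stabilised ylide; the volatile, acid-sensitive aldehyde 6 is never handled, and a stabilised ylide with an alpha-quaternary aldehyde should give the E enoate almost exclusively.

Step 4
Reactants: 7 methyl (2E)-3-(1,3,5-trimethylcyclohexa-2,5-dien-1-yl)prop-2-enoate; 8 methylmagnesium bromide
Product: 9 methyl (3S)-3-(1,3,5-trimethylcyclohexa-2,5-dien-1-yl)butanoate
Conditions: CuI (3 mol%), Tol-BINAP (4.5 mol%), t-BuOMe, −20 °C; 8 added slowly; aq. NH4Cl
Reagents that add atoms: none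
Why: Copper-catalysed asymmetric conjugate addition of a Grignard reagent to an E enoate; the chiral bisphosphine–copper complex differentiates the faces of the beta-carbon and sets C8 (3S in 9), the only stereocentre introduced by a reagent; low temperature and slow addition suppress uncatalysed 1,2-addition.

Step 5
Reactants: 9 methyl (3S)-3-(1,3,5-trimethylcyclohexa-2,5-dien-1-yl)butanoate
Product: 11 (3S)-3-(1,3,5-trimethylcyclohexa-2,5-dien-1-yl)butanenitrile, via primary amide 10 (not isolated)
Conditions: AlMe3, NH3, CH2Cl2, −78 °C → rt (gives Me2AlNH2); then 9, xylene, 110–140 °C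
Reagents that add atoms: dimethylaluminium amide (made from AlMe3 and NH3), C[Al](C)N
Why: Aluminium-amide aminolysis of the ester gives the primary amide 10, which the oxophilic aluminium reagent dehydrates on heating (direct ester-to-nitrile conversion); C8 is beta to the carbonyl and has no acidic hydrogen, so it cannot epimerise.

Step 6
Reactants: 11 (3S)-3-(1,3,5-trimethylcyclohexa-2,5-dien-1-yl)butanenitrile
Product: 13 (3S)-2-methyl-3-(1,3,5-trimethylcyclohexa-2,5-dien-1-yl)butanenitrile (both C2 epimers; C2 is the later C7), via lithiated nitrile 12 (not isolated)
Conditions: LiN(i-Pr)2, THF, −78 °C; then MeI, −78 → 0 °C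
Reagents that add atoms: iodomethane, CI
Why: Alpha-alkylation of a nitrile through its lithio derivative 12; low temperature and one equivalent of base limit double methylation, and the new centre is deliberately left uncontrolled because it is planarised again in step 8.

Step 7
Reactants: 13 (3S)-2-methyl-3-(1,3,5-trimethylcyclohexa-2,5-dien-1-yl)butanenitrile
Product: 15 bis-epoxy nitrile (2-methyl-3-(2,5,7-trimethyl-4,8-dioxatricyclo[5.1.0.0(3,5)]octan-2-yl)butanenitrile; both oxiranes cis to the C1 methyl; both C7 epimers), via mono-epoxide 14 (not isolated)
Conditions: mCPBA (2.5 equiv), NaHCO3, CH2Cl2, 0 °C → rt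
Reagents that add atoms: 3-chloroperoxybenzoic acid, OOC(=O)c1cccc(Cl)c1
Why: Prilezhaev epoxidation of two electron-rich trisubstituted alkenes by way of the mono-epoxide 14; each alkene flanks the quaternary C1, whose branched side chain blocks one face, so both oxygens should enter cis to the C1 methyl; the nitrile is inert to peracid.

Step 8
Reactants: 15 bis-epoxy nitrile
Product: 18 epoxy alcohol nitrile (2,3-epoxy-5-hydroxy-1,3,5,7,8-pentamethylbicyclo[4.2.0]octane-7-carbonitrile; cis ring fusion; nitrile endo; methyls at C1 C7 C8 exo; oxirane plus hydroxyl on the anti face), via potassium nitrile anion 16 (not isolated), via potassium alkoxide 17 (not isolated)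
Conditions: KN(SiMe3)2 (1.2 equiv), toluene, −78 °C → rt; aq. NH4Cl
Reagents that add atoms: none
Why: KN(SiMe3)2 removes the only acidic hydrogen of 15, the one alpha to the nitrile, and gives from either C7 epimer the same planar keteniminate 16. Its carbon attacks the proximal oxirane carbon C6 from the face opposite to the C6–O bond, which forms C6–C7 and releases the tertiary C5 alkoxide 17; the closest known reaction type is the Stork epoxynitrile cyclisation, an established route to cyanocyclobutanes. The one ring closed is the cyclobutane C1–C6–C7–C8, in the 4-exo-tet mode; the 5-endo alternative at C5 is disfavoured because C5 is fully substituted and cannot be reached collinearly through a three-atom tether, and the quaternary C1 in the tether helps closure (Thorpe–Ingold effect). C6 is set by inversion, which makes the ring fusion cis and puts C7 anti to the C5 oxygen. C1 becomes stereogenic through the choice between the two diastereotopic oxiranes, and that choice is controlled by C8: only closure onto C6 lets the C8 methyl lie on the exo face next to the C1 methyl, whereas closure onto C2 would push it under the six-membered ring. C7 is set in the same transition state: the endo position faces the C5 methyl and is taken by the rod-shaped nitrile, so the C7 methyl ends up exo. The step thus needs ring-size selectivity, group selectivity and facial selectivity at C7, secured respectively by the substitution pattern of the oxirane, by the C8 stereocentre and by the small size of the nitrile; the second oxirane survives because its oxygen is on the same face as the new alkoxide and cannot be attacked from the rear, and the alkoxide, anti to C7, cannot reach the nitrile.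

Step 9
Reactants: 18 epoxy alcohol nitrile
Product: 19 5-hydroxy-1,3,5,7,8-pentamethylbicyclo[4.2.0]oct-2-ene-7-carbonitrile (nitrile endo; hydroxyl on the anti face)
Conditions: WCl6 (3 equiv), n-BuLi (6 equiv), THF, −78 °C → rt; then 18, 0 °C → rt
Reagents that add atoms: none
Why: Deoxygenation of an epoxide by oxygen transfer to WCl4 made from WCl6 and n-BuLi, a method known for trisubstituted oxiranes and tolerant of free hydroxyl groups; the alkene geometry is fixed by the ring, the nitrile is inert, and no stereocentre other than the two oxirane carbons is touched.

Step 10
Reactants: 19 5-hydroxy-1,3,5,7,8-pentamethylbicyclo[4.2.0]oct-2-ene-7-carbonitrile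
Product: 21 5-hydroxy-1,3,5,7,8-pentamethylbicyclo[4.2.0]oct-2-ene-7-carbaldehyde (formyl endo), via aluminium aldimine 20 (not isolated)
Conditions: i-Bu2AlH (2.5 equiv), toluene, −78 → 0 °C; then aq. tartaric acid/THF, 0 °C
Reagents that add atoms: water, O
Why: Partial reduction of a nitrile: one hydride adds to give the aluminium aldimine 20 (the first equivalent of i-Bu2AlH is consumed by the hydroxyl), which cannot be reduced further and is hydrolysed in the buffered work-up; C7 has no hydrogen, so the aldehyde cannot epimerise, and the C5 hydroxyl, anti to C7, cannot reach the carbonyl to form a lactol.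

Step 11
Reactants: 21 5-hydroxy-1,3,5,7,8-pentamethylbicyclo[4.2.0]oct-2-ene-7-carbaldehyde; 22 methyl 2-methyl-3-oxopentanoate
Product: 24 methyl 5-hydroxy-5-(5-hydroxy-1,3,5,7,8-pentamethylbicyclo[4.2.0]oct-2-en-7-yl)-2,4-dimethyl-3-oxopentanoate (mixture at the three chain centres), via sodium lithium dianion 23 (not isolated)
Conditions: 22 (3 equiv), NaH, THF, 0 °C; n-BuLi, 0 °C; then 21, −78 → −20 °C; aq. NH4Cl
Reagents that add atoms: none
Why: Aldol addition of the beta-keto ester dianion 23 through its more reactive gamma-carbon to a non-enolisable aldehyde; the excess of 23 compensates for the free hydroxyl, and the new chain stereocentres are of no consequence because they are removed in steps 12 and 13.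

Step 12
Reactants: 24 the hydroxy keto ester
Product: 25 methyl 5-(5-hydroxy-1,3,5,7,8-pentamethylbicyclo[4.2.0]oct-2-en-7-yl)-2,4-dimethyl-3,5-dioxopentanoate
Conditions: Dess–Martin periodinane, NaHCO3, CH2Cl2, rt
Reagents that add atoms: none
Why: Dess–Martin oxidation of the secondary carbinol to the ketone under buffered, non-acidic conditions; the tertiary C5 alcohol cannot be oxidised and the alkene is inert.

Step 13
Reactants: 25 the diketo ester
Product: 26 4-hydroxy-6-(5-hydroxy-1,3,5,7,8-pentamethylbicyclo[4.2.0]oct-2-en-7-yl)-3,5-dimethyl-2H-pyran-2-one
Conditions: DBU, toluene, 60 °C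
Reagents that add atoms: none
Why: Base-mediated cyclisation of a 3,5-diketo ester: the enol oxygen of the C5-chain ketone (the future O1') attacks the ester with loss of methanol and gives the 4-hydroxy-2-pyrone, the standard triketide closure.

Step 14
Reactants: 26 the 4-hydroxy-2-pyrone
Product: 27 6-(5-hydroxy-1,3,5,7,8-pentamethylbicyclo[4.2.0]oct-2-en-7-yl)-2-methoxy-3,5-dimethyl-4H-pyran-4-one
Conditions: MeOTf, CH2Cl2, 0 °C → rt; aq. NaHCO3
Reagents that add atoms: methyl trifluoromethanesulfonate, COS(=O)(=O)C(F)(F)F
Why: O-Methylation of a neutral 4-hydroxy-2-pyrone by a hard alkylating agent takes place at the lactone carbonyl oxygen, the most basic site, and loss of the 4-OH proton on basic work-up gives the 2-methoxy-4-pyrone rather than the 4-methoxy-2-pyrone; the hindered tertiary alcohol and the alkene are much poorer nucleophiles.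

Step 15
Reactants: 27 the pyrone alcohol
Product: 29 2-methoxy-3,5-dimethyl-6-(1,3,5,7,8-pentamethylbicyclo[4.2.0]octa-2,4-dien-7-yl)-4H-pyran-4-one (pyrone endo; methyls at C1 C7 C8 exo), via sulfamate salt 28 (not isolated)
Conditions: Burgess reagent, benzene, rt → 50 °C
Reagents that add atoms: none
Why: Burgess dehydration: the tertiary alcohol forms the sulfamate 28, which undergoes thermal syn elimination without a free carbocation (a C5 cation would be a cyclobutylcarbinyl cation); of the cis hydrogens the allylic one at C4 is the most acidic and its loss gives the conjugated diene; the temperature is kept at or below 50 °C because of the electrocyclic lability of the bicyclo[4.2.0]octadiene.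

Step 16
Reactants: 29 the diene pyrone
Product: 30 target endoperoxide CNP0183511.1
Conditions: O2, hν (visible), methylene blue, CH2Cl2, 0 °C
Reagents that add atoms: dioxygen, O=O
Why: [4+2] Cycloaddition of singlet oxygen to a ring-locked cisoid 1,3-diene (photo-oxygenation); the diene face under which the cyclobutane and its endo pyrone lie is closed, so oxygen should add on the anti face and set C2 and C5 together in the required sense; the cycloaddition is faster than the ene reaction of the allylic hydrogens.

## Compound list

1 | methyl 3,5-dimethylbenzoate | COC(=O)c1cc(C)cc(C)c1 | starting material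
2 | lithium dienolate of methyl 3,5-dimethyl-1,4-dihydrobenzoate | [Li+].COC([O-])=C1C=C(C)CC(C)=C1 | intermediate (not isolated)
3 | methyl 1,3,5-trimethylcyclohexa-2,5-diene-1-carboxylate | COC(=O)C1(C)C=C(C)CC(C)=C1 | intermediate
4 | (1,3,5-trimethylcyclohexa-2,5-dien-1-yl)methanol | OCC1(C)C=C(C)CC(C)=C1 | intermediate
5 | methyl (triphenylphosphoranylidene)acetate | COC(=O)C=P(c1ccccc1)(c1ccccc1)c1ccccc1 | starting material
6 | 1,3,5-trimethylcyclohexa-2,5-diene-1-carbaldehyde | O=CC1(C)C=C(C)CC(C)=C1 | intermediate (not isolated)
7 | methyl (2E)-3-(1,3,5-trimethylcyclohexa-2,5-dien-1-yl)prop-2-enoate | COC(=O)/C=C/C1(C)C=C(C)CC(C)=C1 | intermediate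
8 | methylmagnesium bromide | C[Mg]Br | starting material
9 | methyl (3S)-3-(1,3,5-trimethylcyclohexa-2,5-dien-1-yl)butanoate | COC(=O)C[C@H](C)C1(C)C=C(C)CC(C)=C1 | intermediate
10 | (3S)-3-(1,3,5-trimethylcyclohexa-2,5-dien-1-yl)butanamide | NC(=O)C[C@H](C)C1(C)C=C(C)CC(C)=C1 | intermediate (not isolated)
11 | (3S)-3-(1,3,5-trimethylcyclohexa-2,5-dien-1-yl)butanenitrile | N#CC[C@H](C)C1(C)C=C(C)CC(C)=C1 | intermediate
12 | lithiated nitrile (lithium salt of 11 at C2) | [Li+].N#C[CH-][C@H](C)C1(C)C=C(C)CC(C)=C1 | intermediate (not isolated)
13 | (3S)-2-methyl-3-(1,3,5-trimethylcyclohexa-2,5-dien-1-yl)butanenitrile, both C2 epimers | N#CC(C)[C@H](C)C1(C)C=C(C)CC(C)=C1 | intermediate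
14 | mono-epoxide of 13 (C2–C3 oxirane cis to the C1 methyl shown; the C5–C6 regioisomer forms alongside and converges) | N#CC(C)[C@H](C)[C@@]3(C)[C@@H]4O[C@]4(C)CC(C)=C3 | intermediate (not isolated)
15 | bis-epoxy nitrile, both oxiranes cis to the C1 methyl, both C7 epimers | N#CC(C)[C@H](C)[C@@]3(C)[C@@H]4O[C@]4(C)C[C@]5(C)O[C@H]35 | intermediate
16 | potassium nitrile anion (keteniminate) of 15 | [K+].N#C[C-](C)[C@H](C)[C@@]3(C)[C@@H]4O[C@]4(C)C[C@]5(C)O[C@H]35 | intermediate (not isolated)
17 | potassium C5 alkoxide of 18 | [K+].N#C[C@@]2(C)[C@H](C)[C@@]3(C)[C@@H]4O[C@]4(C)C[C@](C)([O-])[C@@H]23 | intermediate (not isolated)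
18 | 2,3-epoxy-5-hydroxy-1,3,5,7,8-pentamethylbicyclo[4.2.0]octane-7-carbonitrile (nitrile endo; oxirane and hydroxyl on the anti face) | N#C[C@@]2(C)[C@H](C)[C@@]3(C)[C@@H]4O[C@]4(C)C[C@](C)(O)[C@@H]23 | intermediate
19 | 5-hydroxy-1,3,5,7,8-pentamethylbicyclo[4.2.0]oct-2-ene-7-carbonitrile | N#C[C@@]2(C)[C@H](C)[C@@]3(C)C=C(C)C[C@](C)(O)[C@@H]23 | intermediate
20 | N,O-bis(diisobutylaluminio) aldimine of 21 | CC(C)C[Al](CC(C)C)N=C[C@@]2(C)[C@H](C)[C@@]3(C)C=C(C)C[C@](C)(O[Al](CC(C)C)CC(C)C)[C@@H]23 | intermediate (not isolated)
21 | 5-hydroxy-1,3,5,7,8-pentamethylbicyclo[4.2.0]oct-2-ene-7-carbaldehyde | O=C[C@@]2(C)[C@H](C)[C@@]3(C)C=C(C)C[C@](C)(O)[C@@H]23 | intermediate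
22 | methyl 2-methyl-3-oxopentanoate | CCC(=O)C(C)C(=O)OC | starting material
23 | sodium lithium dianion of 22 | [Na+].[Li+].COC(=O)[C-](C)C(=O)[CH-]C | intermediate (not isolated)
24 | methyl 5-hydroxy-5-(bicyclic C7 residue)-2,4-dimethyl-3-oxopentanoate | COC(=O)C(C)C(=O)C(C)C(O)[C@@]2(C)[C@H](C)[C@@]3(C)C=C(C)C[C@](C)(O)[C@@H]23 | intermediate
25 | methyl 5-(bicyclic C7 residue)-2,4-dimethyl-3,5-dioxopentanoate | COC(=O)C(C)C(=O)C(C)C(=O)[C@@]2(C)[C@H](C)[C@@]3(C)C=C(C)C[C@](C)(O)[C@@H]23 | intermediate
26 | 4-hydroxy-6-(5-hydroxy-1,3,5,7,8-pentamethylbicyclo[4.2.0]oct-2-en-7-yl)-3,5-dimethyl-2H-pyran-2-one | O=c1oc([C@@]2(C)[C@H](C)[C@@]3(C)C=C(C)C[C@](C)(O)[C@@H]23)c(C)c(O)c1C | intermediate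
27 | 6-(5-hydroxy-1,3,5,7,8-pentamethylbicyclo[4.2.0]oct-2-en-7-yl)-2-methoxy-3,5-dimethyl-4H-pyran-4-one | COc1oc([C@@]2(C)[C@H](C)[C@@]3(C)C=C(C)C[C@](C)(O)[C@@H]23)c(C)c(=O)c1C | intermediate
28 | triethylammonium N-(methoxycarbonyl)sulfamate ester of 27 at the C5 oxygen | COc1oc([C@@]2(C)[C@H](C)[C@@]3(C)C=C(C)C[C@](C)(OS(=O)(=O)[N-]C(=O)OC)[C@@H]23)c(C)c(=O)c1C.CC[NH+](CC)CC | intermediate (not isolated)
29 | 2-methoxy-3,5-dimethyl-6-(1,3,5,7,8-pentamethylbicyclo[4.2.0]octa-2,4-dien-7-yl)-4H-pyran-4-one | COc1oc([C@@]2(C)[C@H](C)[C@@]3(C)C=C(C)C=C(C)[C@@H]23)c(C)c(=O)c1C | intermediate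
30 | CNP0183511.1, the C2–C5 endoperoxide of 29 on the anti face | COc1oc([C@@]2(C)[C@H](C)[C@@]3(C)[C@@H]4OO[C@@](C)(C=C4C)[C@@H]23)c(C)c(=O)c1C | target

## Step count and least certain steps

Total: 16 steps. Longest linear sequence: 16 steps (1 to 30); 5, 8 and 22 enter as purchased building blocks.

Step 8 (key step). Two things may go wrong.
- Discrimination between the two oxiranes may be incomplete, because closure onto C2 differs from the wanted closure only in where the C8 methyl sits.
- The ring may close with the C7 methyl endo, giving a quaternary centre that cannot be corrected.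

Fallback: set out from 11 and postpone the C7 methyl. Bis-epoxidation of 11 (mCPBA) should give the des-methyl bis-epoxy nitrile F1. Closure with KN(SiMe3)2 then involves a carbanion carrying only hydrogen and nitrile, so the transition state is less crowded and C8 is the only bias; it should give the secondary cyclobutyl nitrile F2. C-methylation of the alkoxide–nitrile dianion of F2 (LiN(i-Pr)2, 2.2 equiv; MeI, 1 equiv; −78 °C) from the open exo face returns to 18.

Step 4. Conjugate transfer of methyl to a beta-carbon that carries a tertiary alkyl group may be too slow, so that 1,2-addition or an unselective background addition takes over.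

Fallback: deliver the smallest nucleophile instead. Set out from 4, oxidised as in step 3 but with 6 worked up. MeMgBr gives 1-(1,3,5-trimethylcyclohexa-2,5-dien-1-yl)ethan-1-ol F3. Dess–Martin oxidation gives the methyl ketone F4. Horner–Wadsworth–Emmons olefination (trimethyl phosphonoacetate, NaH, DME, reflux) gives the E beta-methyl enoate F5. Asymmetric conjugate reduction with a CuH catalyst (Cu(OAc)2, a chiral bisphosphine, polymethylhydrosiloxane, t-BuOH, toluene) returns to 9.

Step 7. Facial control may erode in the second oxygen transfer, since the first oxirane disfavours a cis approach. An isomer with the C2–C3 oxirane on the wrong face still converges (that oxirane is removed in step 9), but one with the C5–C6 oxirane on the wrong face cannot close correctly.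

Fallback: catalyst-controlled, sequential epoxidation. Set out from 13 and use the two antipodes of a fructose-derived ketone catalyst (Shi epoxidation; KHSO5, K2CO3, MeCN/dimethoxymethane/water, 0 °C). The first antipode gives isolated 14 and the second completes 15, each matched with the steric bias. No new compound arises.

Step 9. The Lewis-acidic tungsten species may ionise the trisubstituted oxirane (hydride shift to a C2 ketone) or chlorinate the tertiary alcohol instead of transferring oxygen.

Fallback: a two-stage halohydrin route from 18. Buffered opening (NaI, NaOAc, AcOH/THF, 0 °C) gives the iodohydrin F6; reductive elimination with Zn in AcOH returns to 19.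

Step 11. C–C bond formation may fail at an aldehyde on a fully substituted cyclobutane carbon under the six-membered ring; the bulky secondary carbanion may add reversibly or act only as a base.

Fallback: build the chain with a small nucleophile and reverse the polarity of the second bond. From 21, EtMgBr gives the propyl carbinol F7 and Dess–Martin oxidation gives the ethyl ketone F8. C-acylation of F8 under soft enolisation (MgBr2·OEt2, i-Pr2NEt, methyl 3-chloro-2-methyl-3-oxopropanoate, CH2Cl2) returns to 25.

Step 15. The elimination may lose regiocontrol (toward the C5 methyl or toward C6), or the sulfamate may ionise, followed by cyclobutylcarbinyl ring expansion.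

Fallback: replace the thermal syn elimination by a base-mediated anti elimination of the chlorosulfite (SOCl2, pyridine, CH2Cl2, −20 °C), from 27 directly to 29. The C6 hydrogen is cis to the leaving group and is excluded stereoelectronically, which leaves the allylic C4 hydrogen as the favoured partner. No new compound arises.

## Further compounds

F1 | step 8 | des-methyl bis-epoxy nitrile, 3-(2,5,7-trimethyl-4,8-dioxatricyclo[5.1.0.0(3,5)]octan-2-yl)butanenitrile | N#CC[C@H](C)[C@@]3(C)[C@@H]4O[C@]4(C)C[C@]5(C)O[C@H]35
F2 | step 8 | 2,3-epoxy-5-hydroxy-1,3,5,8-tetramethylbicyclo[4.2.0]octane-7-carbonitrile (C7 epimers) | N#CC2[C@H](C)[C@@]3(C)[C@@H]4O[C@]4(C)C[C@](C)(O)[C@@H]23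
F3 | step 4 | 1-(1,3,5-trimethylcyclohexa-2,5-dien-1-yl)ethan-1-ol | CC(O)C1(C)C=C(C)CC(C)=C1
F4 | step 4 | 1-(1,3,5-trimethylcyclohexa-2,5-dien-1-yl)ethan-1-one | CC(=O)C1(C)C=C(C)CC(C)=C1
F5 | step 4 | methyl (2E)-3-(1,3,5-trimethylcyclohexa-2,5-dien-1-yl)but-2-enoate | COC(=O)/C=C(\C)C1(C)C=C(C)CC(C)=C1
F0 | step 7 | none | none
F6 | step 9 | 2,5-dihydroxy-3-iodo-1,3,5,7,8-pentamethylbicyclo[4.2.0]octane-7-carbonitrile (iodide trans to the C2 hydroxyl) | N#C[C@@]2(C)[C@H](C)[C@@]3(C)[C@H](O)[C@@](C)(I)C[C@](C)(O)[C@@H]23
F7 | step 11 | 1-(5-hydroxy-1,3,5,7,8-pentamethylbicyclo[4.2.0]oct-2-en-7-yl)propan-1-ol | CCC(O)[C@@]2(C)[C@H](C)[C@@]3(C)C=C(C)C[C@](C)(O)[C@@H]23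
F8 | step 11 | 1-(5-hydroxy-1,3,5,7,8-pentamethylbicyclo[4.2.0]oct-2-en-7-yl)propan-1-one | CCC(=O)[C@@]2(C)[C@H](C)[C@@]3(C)C=C(C)C[C@](C)(O)[C@@H]23
F0 | step 15 | none | none
A1 | alternative 1 | trimethylsilyl enol ether of the 7-(silyloxymethyl)bicyclo[3.2.0]heptan-2-one | CC(C)(C)[Si](C)(C)OC[C@@]2(C)[C@H](C)[C@@]3(C)C(O[Si](C)(C)C)=C[C@@H](C)[C@@H]23
A2 | alternative 1 | chloro(methyl)carbene | C[C]Cl
A3 | alternative 1 | bicyclo[4.2.0]oct-3-en-2-one | CC(C)(C)[Si](C)(C)OC[C@@]2(C)[C@H](C)[C@@]3(C)C(=O)C(C)=C[C@@H](C)[C@@H]23
A4 | alternative 2 | 1,3,5-trimethyl-4-oxocyclohexa-2,5-dien-1-yl (2E)-2-methylbut-2-enoate (quinol tiglate) | C/C=C(\C)C(=O)OC1(C)C=C(C)C(=O)C(C)=C1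
A5 | alternative 2 | tricyclic enone lactone | O=C4[C@@]2(C)[C@H](C)[C@@]3(C)C(=O)C(C)=C[C@@](C)(O4)[C@@H]23
A6 | alternative 3 | 2,2,5-trimethyl-6-(bicyclic C7 residue, C5 triethylsilyl ether)-4H-1,3-dioxin-4-one | CC1=C(OC(C)(C)OC1=O)[C@@]2(C)[C@H](C)[C@@]3(C)C=C(C)C[C@](C)(O[Si](CC)(CC)CC)[C@@H]23
A7 | alternative 3 | acylketene from A6 | O=C=C(C)C(=O)[C@@]2(C)[C@H](C)[C@@]3(C)C=C(C)C[C@](C)(O[Si](CC)(CC)CC)[C@@H]23
A8 | alternative 3 | 1-methoxypropyne | COC#CC
A9 | alternative 3 | pyrone-bearing bicyclo[4.2.0]oct-2-ene triethylsilyl ether | COc1oc([C@@]2(C)[C@H](C)[C@@]3(C)C=C(C)C[C@](C)(O[Si](CC)(CC)CC)[C@@H]23)c(C)c(=O)c1C
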